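**Retrosynthetic overview**
1. Target 40 ⇐ C8 angelate and C5 (R)-2-methylbutanoate (put on last) ⇐ α-methylene-γ-lactone closed from C12 onto O6 ⇐ 2,3-epoxy-4-ol 28 ⇐ (E)-cyclodecenone 23, whose C3=C4 alkene is shifted and oxidised (epoxide, selenide, selenoxide, hydroxyl-directed epoxidation).
2. Feature used: in the ten-membered carbocycle the ketone carbon C9 and the methyl carbinol carbon C4 are 1,6-related and joined on one side by C10(HMe)–C1H2–C2–C3 (the oxirane carbons), the pattern of a cyclodec-5-enone. Ketone 23 therefore comes from the trans-1,2-divinylcyclohexanol 20 by anionic oxy-Cope ring expansion (C4–C9 broken, C1–C2 made), the enolate being methylated at C10.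
3. 20 ⇐ (S)-carvone: vinyl addition to C=O, directed epoxidation and semipinacol vinyl shift (quaternary C4); enol triflate and Stille coupling (9-vinyl diene); α-hydroxylation and directed reduction (trans-5,6-diol); diene monoepoxide opened by p-methoxybenzyl oxide (C8 and C9).
4. Rings in order: cyclohexane (from carvone), ten-membered ring (step 17, ring expansion), oxirane (step 21), γ-lactone (step 24).

Key step: step 17

Numbering: C1–C10 are the ring carbons of the target (C1 CH2, C2/C3 oxirane, C4 C(Me)OH, C5 CH–O-acyl, C6 CH–O-lactone, C7, C8 CH–OAng, C9 C=O, C10 CHMe); C11–C13 are the lactone carbons (C12 C=O, C13 =CH2). The same numbers are used for the cyclohexane intermediates: carvone C=O is C9, its methyl-bearing carbon C4, then C5, C6, C7 (carrying C11–C13) and C8.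

Remark on the chemistry: the carbinol carbon of 20 carries vinyl and the C10 methyl is added as MeI, because the chair transition state gives a ring-trans enolate whose only free lobe at C10 is the outer, equatorial one; a proton put there would leave a methyl group axial (10-epi), whereas a methyl group put there is equatorial as in the target. (S)-Carvone is the enantiomer whose carbonyl carbon maps onto C9 with the correct C7.

**Route**

Step 1
Reactants: 1 (S)-carvone
Product: 2 12-chlorocarvone [(S)-5-(3-chloroprop-1-en-2-yl)-2-methylcyclohex-2-en-1-one]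
Conditions: Ca(OCl)2, CO2 (s), CH2Cl2/H2O, 0 °C
Reagents that add atoms: calcium hypochlorite, [Ca+2].[O-]Cl.[O-]Cl
Why: Ene-type allylic chlorination by HOCl should attack only the electron-rich 1,1-disubstituted side-chain alkene (the enone alkene is deactivated) and move the double bond into the former methyl group, so C12 is functionalised without touching C7.

Step 2
Reactants: 2 12-chlorocarvone
Product: 4 12-hydroxycarvone [(S)-5-(3-hydroxyprop-1-en-2-yl)-2-methylcyclohex-2-en-1-one], via allylic acetate 3 (not isolated)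
Conditions: KOAc, NaI (cat.), DMF, 60 °C; then K2CO3 (cat.), MeOH, rt
Reagents that add atoms: potassium acetate, CC(=O)[O-].[K+]
Why: SN2 displacement of the primary allylic chloride by acetate followed by base-catalysed transesterification should free the primary allylic alcohol under conditions too mild to touch the enone.

Step 3
Reactants: 4 12-hydroxycarvone
Product: 5 triisopropylsilyl ether of 4
Conditions: i-Pr3SiCl, imidazole, DMF, rt
Reagents that add atoms: chlorotriisopropylsilane, CC(C)[Si](Cl)(C(C)C)C(C)C
Why: Standard silylation of a primary alcohol; the TIPS ether is chosen because it should survive the Grignard reagent, amide bases and the hot alkoxide of step 16.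

Step 4
Reactants: 5 TIPS ether
Product: 6 tertiary alcohol (9-vinyl-9-ol; vinyl trans and OH cis to the C7 side chain; C4=C5 alkene kept)
Conditions: CH2=CHMgBr, THF, −78 → −20 °C; H2O
Reagents that add atoms: vinylmagnesium bromide, C=C[Mg]Br
Why: 1,2-Addition of the Grignard reagent to the enone carbonyl is expected to occur by axial attack anti to the C7 side chain, as in hydride reductions of carvone, which puts vinyl trans and OH cis to the side chain.

Step 5
Reactants: 6 tertiary alcohol
Product: 7 4,5-epoxy-9-ol (oxirane oxygen cis to the C9 hydroxyl and to the side chain)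
Conditions: VO(acac)2 (cat.), t-BuOOH, CH2Cl2, 0 °C → rt
Reagents that add atoms: tert-butyl hydroperoxide, CC(C)(C)OO
Why: Vanadium-catalysed hydroxyl-directed epoxidation of the tertiary allylic alcohol should select the trisubstituted C4=C5 ring alkene over the vinyl and side-chain alkenes and deliver oxygen syn to the C9 hydroxyl.

Step 6
Reactants: 7 epoxy alcohol
Product: 8 5-hydroxy-9-ketone with quaternary C4 (methyl cis, vinyl trans to the C7 side chain; 5-OH cis to it)
Conditions: BF3·OEt2 (0.3 equiv), CH2Cl2, −78 → −40 °C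
Reagents that add atoms: none
Why: Semipinacol rearrangement of the 2,3-epoxy alcohol: the tertiary C4–O bond ionises and the vinyl group, anti-periplanar to it, shifts from C9 to C4 with inversion, which regenerates the C9 ketone and fixes the quaternary centre.

Step 7
Reactants: 8 hydroxy ketone
Product: 9 5-O-triethylsilyl ether of 8
Conditions: Et3SiCl, imidazole, DMF, rt
Reagents that add atoms: chlorotriethylsilane, CC[Si](Cl)(CC)CC
Why: Silylation protects the β-hydroxyl against retro-aldol cleavage and O-sulfonylation in the next step.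

Step 8
Reactants: 9 silyl ether
Product: 11 C9 enol triflate (C8=C9), via potassium enolate 10 (not isolated)
Conditions: KHMDS, THF, −78 °C; PhNTf2, −78 → 0 °C
Reagents that add atoms: N-phenylbis(trifluoromethanesulfonimide), O=S(=O)(N(c1ccccc1)S(=O)(=O)C(F)(F)F)C(F)(F)F
Why: With C4 quaternary the ketone can enolise only toward C8, so deprotonation and O-triflation should give a single enol triflate.

Step 9
Reactants: 11 enol triflate
Product: 12 9-vinyl-8(9)-ene (a 1-vinylcyclohexene; 5-OTES)
Conditions: Bu3SnCH=CH2, Pd(PPh3)4 (cat.), LiCl, THF, 65 °C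
Reagents that add atoms: tributyl(vinyl)stannane, C=C[Sn](CCCC)(CCCC)CCCC
Why: Stille coupling of the enol triflate with the vinylstannane installs the C9 vinyl group (future C10 and C1).

Step 10
Reactants: 12 diene silyl ether
Product: 13 C5 alcohol
Conditions: PPTS (cat.), MeOH, rt
Reagents that add atoms: none
Why: Acid-catalysed methanolysis should remove the secondary TES ether while the primary TIPS ether and the diene stay untouched.

Step 11
Reactants: 13 alcohol
Product: 14 C5 ketone
Conditions: Dess–Martin periodinane, NaHCO3, CH2Cl2, rt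
Reagents that add atoms: none
Why: Dess–Martin oxidation of the secondary alcohol; the β,γ-unsaturated ketone cannot move into conjugation because C4 is quaternary.

Step 12
Reactants: 14 ketone
Product: 16 6-hydroxy-5-ketone (6-OH trans to the C7 side chain), via potassium enolate 15 (not isolated)
Conditions: KHMDS, THF, −78 °C; 2-(phenylsulfonyl)-3-phenyloxaziridine; AcOH
Reagents that add atoms: 2-(phenylsulfonyl)-3-phenyloxaziridine, O=S(=O)(N1OC1c1ccccc1)c1ccccc1
Why: The enolate can form only toward C6 and should be oxidised by the N-sulfonyloxaziridine on the face away from the adjacent C7 side chain (enolate α-hydroxylation).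

Step 13
Reactants: 16 α-hydroxy ketone
Product: 17 trans-5,6-diol (5-OH cis, 6-OH trans to the side chain)
Conditions: Me4NBH(OAc)3, MeCN/AcOH, −20 °C
Reagents that add atoms: none
Why: Hydroxyl-directed triacetoxyborohydride reduction: the C6 hydroxyl binds boron and hydride is delivered to the same face of the C5 ketone, which should give the trans-diol.

Step 14
Reactants: 17 diol
Product: 18 trans-fused 5,6-acetonide
Conditions: 2-methoxypropene, PPTS (cat.), CH2Cl2, 0 °C
Reagents that add atoms: 2-methoxypropene, COC(C)=C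
Why: Acetalisation under kinetic conditions ties the diequatorial trans-diol into a trans-fused dioxolane, which also locks the ring in the conformation with the C4 methyl axial.

Step 15
Reactants: 18 acetonide
Product: 19 8,9-epoxide (oxirane oxygen trans to the side chain and to the C4 methyl)
Conditions: mCPBA, NaHCO3, CH2Cl2, −20 °C
Reagents that add atoms: 3-chloroperbenzoic acid, OOC(=O)c1cccc(Cl)c1
Why: The peracid should take the most electron-rich alkene, the trisubstituted ring alkene of the diene, from the face opposite to the pseudo-axial C4 methyl.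

Step 16
Reactants: 19 vinyl epoxide
Product: 20 rearrangement precursor (C7 side chain, O5, C4 methyl, C9 vinyl and 8-OPMB on one face; O6, C4 vinyl and 9-OH on the other)
Conditions: NaH (0.3 equiv), 4-MeOC6H4CH2OH (solvent), 70 °C
Reagents that add atoms: 4-methoxybenzyl alcohol, COc1ccc(CO)cc1
Why: Base-catalysed alcoholysis of the epoxide: the alkoxide can attack only the secondary carbon C8 (C9 is fully substituted) and does so trans-diaxially (Fürst–Plattner rule) with inversion, giving the axial C8 ether cis to the side chain and leaving the C9 oxygen axial with its vinyl group equatorial.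

Step 17
Reactants: 20 rearrangement precursor
Product: 23 (E)-cyclodecenone (9-ketone, 10-methyl, E-C3=C4, 5,6-acetonide, 8-OPMB), via potassium alkoxide 21 (not isolated), via potassium enolate 22 (not isolated)
Conditions: KH, 18-crown-6, THF, 0 °C → rt; then MeI, −78 → 0 °C
Reagents that add atoms: iodomethane, CI
Why: KH/18-crown-6 converts 20 into the dissociated potassium alkoxide 21, whose [3,3] sigmatropic shift breaks C4–C9 and joins the two vinyl termini (C1–C2), the carbinol carbon emerging as the C9 enolate 22; the closest known reaction is the anionic oxy-Cope ring expansion of 1,2-divinylcyclohexanols to cyclodec-5-enones with alkylation of the enolate in the same flask. The ten-membered ring is not closed end to end but opened out of the cyclohexane by a four-atom ring expansion, the only new bond being made between two CH2 termini already held gauche, so no dilution is needed. The trans-fused acetonide fixes the chair in which both vinyl groups are equatorial, and the chair transition state that follows gives the E C3=C4 alkene and a ring-trans enolate. The new stereocentre C10 is set by the planar chirality of this enolate: its inner lobe faces the C3=C4 bond across the ring, so methyl iodide adds to the outer (equatorial) lobe and the methyl group ends up equatorial as in the target, whereas a proton delivered to the same lobe would have left a pre-installed methyl group axial. The step needs C- rather than O-methylation and no proton exchange with the aligned C8–H, which the soft electrophile, its excess and trapping at −78 °C directly after rearrangement should secure, and the enolate can only be the C9=C10 one because the bond reorganisation itself forms it. C5–C8 are not touched.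

Step 18
Reactants: 23 cyclodecenone
Product: 24 3,4-epoxide (trans-oxirane, oxygen on the outer face)
Conditions: mCPBA, NaHCO3, CH2Cl2, −20 → 0 °C
Reagents that add atoms: 3-chloroperbenzoic acid, OOC(=O)c1cccc(Cl)c1
Why: The trisubstituted C3=C4 alkene is far more nucleophilic than the 1,1-disubstituted allylic-ether alkene, and in the crown conformer born in step 17 its π bond stands perpendicular to the ring with C9 across the inner face, so peripheral epoxidation should place the C4 oxygen as in the target.

Step 19
Reactants: 24 epoxide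
Product: 25 3-phenylseleno-4-ol
Conditions: PhSeSePh, NaBH4, EtOH, 0 °C → rt; AcOH (0.2 equiv); then 24, 45 °C
Reagents that add atoms: diphenyl diselenide, c1ccc(cc1)[Se][Se]c1ccccc1
Why: The selenolate should open the trisubstituted epoxide by SN2 attack at the less substituted carbon C3, leaving the C4 oxygen with its configuration as the tertiary alcohol.

Step 20
Reactants: 25 hydroxy selenide
Product: 27 (2E)-2-en-4-ol (tertiary allylic alcohol), via selenoxide 26 (not isolated)
Conditions: mCPBA, CH2Cl2, −78 °C; then i-Pr2NH, −78 °C → rt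
Reagents that add atoms: none
Why: Selenoxide syn-elimination can go only toward C2 (C4 carries no hydrogen) and, as syn-eliminations in ten-membered rings do, should give the E alkene.

Step 21
Reactants: 27 allylic alcohol
Product: 28 2,3-epoxy-4-ol
Conditions: VO(acac)2 (cat.), t-BuOOH, CH2Cl2, 0 °C → rt
Reagents that add atoms: tert-butyl hydroperoxide, CC(C)(C)OO
Why: Vanadium-catalysed epoxidation directed by the tertiary C4 hydroxyl (O–C4–C3=C2 dihedral near 45°, ring bond C4–C5 anti to the incoming oxygen) should deliver oxygen to the outer face of the E alkene syn to the hydroxyl, which is the trans-oxirane of the target.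

Step 22
Reactants: 28 epoxy alcohol
Product: 29 primary allylic alcohol (C12–OH)
Conditions: TBAF, AcOH, THF, 0 °C → rt
Reagents that add atoms: none
Why: Fluoride cleaves the primary TIPS ether, and acetic acid buffers the medium so that the α-alkoxy ketone should not epimerise.

Step 23
Reactants: 29 alcohol
Product: 30 tetraol (4-, 5-, 6- and 12-OH free; 8-OPMB)
Conditions: PPTS (cat.), MeOH, rt
Reagents that add atoms: none
Why: The strained trans-fused acetonide should be methanolysed under acid catalysis mild enough to leave the epoxide and the PMB ether intact.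

Step 24
Reactants: 30 tetraol
Product: 33 12,6-lactone (α-methylene-γ-lactone; 4- and 5-OH free, 8-OPMB), via enal 31 (not isolated), via lactol 32 (not isolated)
Conditions: MnO2 (excess), CH2Cl2, rt
Reagents that add atoms: none
Why: MnO2 oxidises only the allylic primary alcohol; the enal closes to the five-membered lactol with the C6 hydroxyl (5-exo-trig; O8 is blocked, O5 would give a six-membered ring) and the lactol is oxidised on to the lactone.

Step 25
Reactants: 33 lactone; 34 (R)-2-methylbutanoic acid
Product: 36 5-O-[(R)-2-methylbutanoyl] ester, via mixed anhydride 35 (not isolated)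
Conditions: 34, 2,4,6-Cl3C6H2COCl, Et3N, THF, rt; then 33, DMAP (cat.), toluene, rt
Reagents that add atoms: none
Why: Yamaguchi esterification should acylate the only free secondary hydroxyl (C5), the tertiary C4 hydroxyl being too hindered, without enolising the α-stereocentre of the acid.

Step 26
Reactants: 36 ester
Product: 37 8-alcohol
Conditions: DDQ, CH2Cl2/pH 7 buffer, 0 °C → rt
Reagents that add atoms: none
Why: Oxidative cleavage of the p-methoxybenzyl ether by DDQ in wet dichloromethane should free the C8 hydroxyl without affecting the epoxide, the ester or the α-methylene lactone.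

Step 27
Reactants: 37 8-alcohol; 38 angelic acid
Product: 40 CNP0217571.1, via angelic mixed anhydride 39 (not isolated)
Conditions: 38, 2,4,6-Cl3C6H2COCl, Et3N, toluene, rt; then 37, 80 °C
Reagents that add atoms: none
Why: Acylation with the preformed angelic 2,4,6-trichlorobenzoic anhydride without a nucleophilic catalyst (Yamaguchi-type) is the established way to form angelates without Z to E isomerisation, and the tertiary C4 hydroxyl stays free.

**Compound list**

1 | (S)-(+)-carvone | CC1=CC[C@H](C(C)=C)CC1=O | starting material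
2 | 12-chlorocarvone, (S)-5-(3-chloroprop-1-en-2-yl)-2-methylcyclohex-2-en-1-one | CC1=CC[C@H](C(=C)CCl)CC1=O | intermediate
3 | allylic acetate of 4 (formed in the flask) | CC1=CC[C@H](C(=C)COC(C)=O)CC1=O | intermediate
4 | 12-hydroxycarvone, (S)-5-(3-hydroxyprop-1-en-2-yl)-2-methylcyclohex-2-en-1-one | CC1=CC[C@H](C(=C)CO)CC1=O | intermediate
5 | TIPS ether of 4 | CC1=CC[C@H](C(=C)CO[Si](C(C)C)(C(C)C)C(C)C)CC1=O | intermediate
6 | 9-vinyl-9-ol (vinyl trans, OH cis to the C7 side chain; C4=C5) | CC1=CC[C@H](C(=C)CO[Si](C(C)C)(C(C)C)C(C)C)C[C@@]1(O)C=C | intermediate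
7 | 4,5-epoxy-9-ol (oxirane oxygen cis to 9-OH and to the side chain) | C[C@@]12O[C@@H]1C[C@H](C(=C)CO[Si](C(C)C)(C(C)C)C(C)C)C[C@@]2(O)C=C | intermediate
8 | 5-hydroxy-9-ketone, quaternary C4 (methyl cis, vinyl trans to the side chain; 5-OH cis) | O=C1C[C@@H](C(=C)CO[Si](C(C)C)(C(C)C)C(C)C)C[C@@H](O)[C@]1(C)C=C | intermediate
9 | 5-O-triethylsilyl ether of 8 | O=C1C[C@@H](C(=C)CO[Si](C(C)C)(C(C)C)C(C)C)C[C@@H](O[Si](CC)(CC)CC)[C@]1(C)C=C | intermediate
10 | potassium C8=C9 enolate of 9 (formed in the flask) | [K+].[O-]C1=C[C@@H](C(=C)CO[Si](C(C)C)(C(C)C)C(C)C)C[C@@H](O[Si](CC)(CC)CC)[C@]1(C)C=C | intermediate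
11 | C9 enol triflate (C8=C9) | O=S(=O)(OC1=C[C@@H](C(=C)CO[Si](C(C)C)(C(C)C)C(C)C)C[C@@H](O[Si](CC)(CC)CC)[C@]1(C)C=C)C(F)(F)F | intermediate
12 | 9-vinyl-8(9)-ene with 5-OTES | C=CC1=C[C@@H](C(=C)CO[Si](C(C)C)(C(C)C)C(C)C)C[C@@H](O[Si](CC)(CC)CC)[C@]1(C)C=C | intermediate
13 | C5 alcohol | C=CC1=C[C@@H](C(=C)CO[Si](C(C)C)(C(C)C)C(C)C)C[C@@H](O)[C@]1(C)C=C | intermediate
14 | C5 ketone | C=CC1=C[C@@H](C(=C)CO[Si](C(C)C)(C(C)C)C(C)C)CC(=O)[C@]1(C)C=C | intermediate
15 | potassium C5=C6 enolate of 14 (formed in the flask) | C=CC1=C[C@@H](C(=C)CO[Si](C(C)C)(C(C)C)C(C)C)C=C([O-])[C@]1(C)C=C.[K+] | intermediate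
16 | 6-hydroxy-5-ketone (6-OH trans to the side chain) | C=CC1=C[C@@H](C(=C)CO[Si](C(C)C)(C(C)C)C(C)C)[C@H](O)C(=O)[C@]1(C)C=C | intermediate
17 | trans-5,6-diol (5-OH cis, 6-OH trans to the side chain) | C=CC1=C[C@@H](C(=C)CO[Si](C(C)C)(C(C)C)C(C)C)[C@H](O)[C@@H](O)[C@]1(C)C=C | intermediate
18 | trans-fused 5,6-acetonide | C=C(CO[Si](C(C)C)(C(C)C)C(C)C)[C@H]1[C@@H]2OC(C)(C)O[C@H]2[C@](C)(C=C)C(C=C)=C1 | intermediate
19 | 8,9-epoxide (oxygen trans to the side chain and to the C4 methyl) | C=C(CO[Si](C(C)C)(C(C)C)C(C)C)[C@H]1[C@@H]2OC(C)(C)O[C@H]2[C@](C)(C=C)[C@]3(C=C)O[C@H]13 | intermediate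
20 | rearrangement precursor: trans-4,9-divinyl-9-ol with axial 8-OPMB, 5,6-acetonide and TIPS-oxymethylvinyl at C7 | C=C(CO[Si](C(C)C)(C(C)C)C(C)C)[C@H]1[C@@H]2OC(C)(C)O[C@H]2[C@](C)(C=C)[C@@](O)(C=C)[C@H]1OCc1ccc(OC)cc1 | intermediate
21 | potassium alkoxide of 20 (formed in the flask) | C=C(CO[Si](C(C)C)(C(C)C)C(C)C)[C@H]1[C@@H]2OC(C)(C)O[C@H]2[C@](C)(C=C)[C@@]([O-])(C=C)[C@H]1OCc1ccc(OC)cc1.[K+] | intermediate
22 | potassium enolate (C9=C10 ring-trans, C3=C4 E; formed in the flask) | C=C(CO[Si](C(C)C)(C(C)C)C(C)C)[C@@H]1[C@H](OCc2ccc(OC)cc2)/C([O-])=C/CC/C=C(\C)[C@@H]2OC(C)(C)O[C@@H]12.[K+] | intermediate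
23 | (E)-cyclodecenone: 9-ketone, 10-methyl, E-C3=C4, 5,6-acetonide, 8-OPMB | C=C(CO[Si](C(C)C)(C(C)C)C(C)C)[C@@H]1[C@H](OCc2ccc(OC)cc2)C(=O)[C@@H](C)CC/C=C(\C)[C@@H]2OC(C)(C)O[C@@H]12 | intermediate
24 | 3,4-epoxide of 23 | C=C(CO[Si](C(C)C)(C(C)C)C(C)C)[C@@H]1[C@H](OCc2ccc(OC)cc2)C(=O)[C@@H](C)CC[C@@H]3O[C@@]3(C)[C@@H]2OC(C)(C)O[C@@H]12 | intermediate
25 | 3-phenylseleno-4-ol | C=C(CO[Si](C(C)C)(C(C)C)C(C)C)[C@@H]1[C@H](OCc2ccc(OC)cc2)C(=O)[C@@H](C)CC[C@@H]([Se]c3ccccc3)[C@@](C)(O)[C@@H]2OC(C)(C)O[C@@H]12 | intermediate
26 | selenoxide of 25 (formed in the flask) | C=C(CO[Si](C(C)C)(C(C)C)C(C)C)[C@@H]1[C@H](OCc2ccc(OC)cc2)C(=O)[C@@H](C)CC[C@@H]([Se](=O)c3ccccc3)[C@@](C)(O)[C@@H]2OC(C)(C)O[C@@H]12 | intermediate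
27 | (2E)-2-en-4-ol (tertiary allylic alcohol) | C=C(CO[Si](C(C)C)(C(C)C)C(C)C)[C@@H]1[C@H](OCc2ccc(OC)cc2)C(=O)[C@@H](C)C/C=C/[C@@](C)(O)[C@@H]2OC(C)(C)O[C@@H]12 | intermediate
28 | 2,3-epoxy-4-ol | C=C(CO[Si](C(C)C)(C(C)C)C(C)C)[C@@H]1[C@H](OCc2ccc(OC)cc2)C(=O)[C@@H](C)C[C@@H]3O[C@H]3[C@@](C)(O)[C@@H]2OC(C)(C)O[C@@H]12 | intermediate
29 | primary allylic alcohol (12-OH) | C=C(CO)[C@@H]1[C@H](OCc2ccc(OC)cc2)C(=O)[C@@H](C)C[C@@H]3O[C@H]3[C@@](C)(O)[C@@H]2OC(C)(C)O[C@@H]12 | intermediate
30 | tetraol (4-, 5-, 6-, 12-OH; 8-OPMB) | C=C(CO)[C@@H]1[C@H](OCc2ccc(OC)cc2)C(=O)[C@@H](C)C[C@@H]3O[C@H]3[C@@](C)(O)[C@H](O)[C@H]1O | intermediate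
31 | C12 enal (formed in the flask) | C=C(C=O)[C@@H]1[C@H](OCc2ccc(OC)cc2)C(=O)[C@@H](C)C[C@@H]3O[C@H]3[C@@](C)(O)[C@H](O)[C@H]1O | intermediate
32 | 12,6-lactol (formed in the flask) | C=C1C(O)O[C@H]2[C@H]1[C@H](OCc3ccc(OC)cc3)C(=O)[C@@H](C)C[C@@H]4O[C@H]4[C@@](C)(O)[C@@H]2O | intermediate
33 | 12,6-lactone with 8-OPMB, 4- and 5-OH free | C=C1C(=O)O[C@H]2[C@H]1[C@H](OCc3ccc(OC)cc3)C(=O)[C@@H](C)C[C@@H]4O[C@H]4[C@@](C)(O)[C@@H]2O | intermediate
34 | (R)-2-methylbutanoic acid | CC[C@@H](C)C(=O)O | starting material
35 | (R)-2-methylbutanoic 2,4,6-trichlorobenzoic anhydride (formed in the flask) | CC[C@@H](C)C(=O)OC(=O)c1c(Cl)cc(Cl)cc1Cl | intermediate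
36 | 5-O-[(R)-2-methylbutanoyl] ester of 33 | C=C1C(=O)O[C@H]2[C@H]1[C@H](OCc3ccc(OC)cc3)C(=O)[C@@H](C)C[C@@H]4O[C@H]4[C@@](C)(O)[C@@H]2OC(=O)[C@H](C)CC | intermediate
37 | 8-alcohol | C=C1C(=O)O[C@H]2[C@H]1[C@H](O)C(=O)[C@@H](C)C[C@@H]3O[C@H]3[C@@](C)(O)[C@@H]2OC(=O)[C@H](C)CC | intermediate
38 | angelic acid, (Z)-2-methylbut-2-enoic acid | C/C=C(/C)C(=O)O | starting material
39 | angelic 2,4,6-trichlorobenzoic anhydride (formed in the flask) | C/C=C(/C)C(=O)OC(=O)c1c(Cl)cc(Cl)cc1Cl | intermediate
40 | CNP0217571.1 | C=C1C(=O)O[C@H]2[C@H]1[C@H](OC(=O)/C(C)=C\C)C(=O)[C@@H](C)C[C@@H]1O[C@H]1[C@@](C)(O)[C@@H]2OC(=O)[C@H](C)CC | target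

Total step count: 27. Longest linear sequence: 27 steps from (S)-carvone (34 and 38 are used as bought).

**Steps most likely to fail**

Step 16. The alkoxide has to attack a secondary carbon that is shielded by the axial C4 methyl and flanked by the C7 side chain. Conjugate opening at the vinyl terminus, base-induced isomerisation of the oxirane, or rearrangement of the product alkoxide already at 70 °C may compete. Fallback: starting from 19, the epoxide is opened with the smaller hydroxide ion in a protic medium (KOH, DMSO/H2O, 90 °C) to the 8,9-diol F1. The secondary hydroxyl of F1 is then etherified selectively (NaH 1 equiv, 4-methoxybenzyl chloride, Bu4NI, THF, 0 °C; the tertiary alkoxide is far more hindered), which returns to 20.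

Step 17. The crown-ether-separated enolate may be methylated on oxygen, may exchange a proton with the aligned C8–H before methyl iodide arrives, or may turn its face over (C10–H passing through the ring) before it is trapped, which would erode C10. Fallback: starting from 20, the alcohol is silylated (1-(trimethylsilyl)imidazole, CH2Cl2) to the trimethylsilyl ether F2. This is rearranged thermally through the same chair (siloxy-Cope, toluene in a sealed tube, about 200 °C) to the trimethylsilyl enol ether F3. F3 is cleaved with MeLi (THF, 0 °C) to the lithium enolate F4, which is C-methylated with MeI/HMPA at −78 °C and returns to 23.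

Step 19. In the ground-state conformer the back side of C3 points into the ring, so the SN2 opening may be slow. Reduction of the ketone by residual hydride or transannular closure of the C4 alkoxide onto C9 could then take over. Fallback: starting from 23 (bypassing 24–26), a Schenck ene reaction with singlet oxygen (O2, tetraphenylporphyrin, hν, CH2Cl2, −20 °C) adds oxygen to C4 from the outer face with transfer of an allylic hydrogen from C2 and gives the tertiary allylic hydroperoxide F5. Reduction of F5 with PPh3 returns to 27.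

Further compounds
F1 | step 16 | 8,9-diol (8-OH cis to the side chain, tertiary 9-OH) | C=C(CO[Si](C(C)C)(C(C)C)C(C)C)[C@H]1[C@@H]2OC(C)(C)O[C@H]2[C@](C)(C=C)[C@@](O)(C=C)[C@H]1O
F2 | step 17 | 9-O-trimethylsilyl ether of 20 | C=C(CO[Si](C(C)C)(C(C)C)C(C)C)[C@H]1[C@@H]2OC(C)(C)O[C@H]2[C@](C)(C=C)[C@@](O[Si](C)(C)C)(C=C)[C@H]1OCc1ccc(OC)cc1
F3 | step 17 | trimethylsilyl enol ether (C9=C10 ring-trans, C3=C4 E) | C=C(CO[Si](C(C)C)(C(C)C)C(C)C)[C@@H]1[C@H](OCc2ccc(OC)cc2)/C(O[Si](C)(C)C)=C/CC/C=C(\C)[C@@H]2OC(C)(C)O[C@@H]12
F4 | step 17 | lithium enolate (C9=C10 ring-trans) | C=C(CO[Si](C(C)C)(C(C)C)C(C)C)[C@@H]1[C@H](OCc2ccc(OC)cc2)/C([O-])=C/CC/C=C(\C)[C@@H]2OC(C)(C)O[C@@H]12.[Li+]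
F5 | step 19 | tertiary allylic hydroperoxide (4-OOH, E-C2=C3) | C=C(CO[Si](C(C)C)(C(C)C)C(C)C)[C@@H]1[C@H](OCc2ccc(OC)cc2)C(=O)[C@@H](C)C/C=C/[C@@](C)(OO)[C@@H]2OC(C)(C)O[C@@H]12
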